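Take the product of each run at its first reading and count it against the reagent, assuming one reagent spent per product made.

the same everywhere: precatalyst 50 mM

| run | starting material | reagent | remark |
|---|---|---|---|
| west | 0.50 M | 2 M | run made earlier |
| north-east | 0.75 M | 2 M | run made earlier |
| north-west | 1 M | 1 M | run made earlier |
| flask | 1.0 M | 2.00 M |  |

| run | time / h | product / % | starting material / % |
|---|---|---|---|
| west | 1.33 | 61.2 | 38.7 |
| west | 2.50 | 85.1 | 16.1 |
| west | 5.00 | 97.9 | 1.9 |
| west | 10.0 | 100.6 | 0 |
| west | 20.0 | 99.6 | 0.3 |
| north-east | 1.33 | 44.2 | 53.9 |
| north-east | 2.50 | 65.6 | 33.3 |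
| north-east | 5.00 | 86.0 | 13.2 |
| north-east | 10.0 | 98.0 | 1.5 |
| north-east | 20.0 | 99.9 | 0 |
| north-west | 1.33 | 17.8 | 81.4 |
| north-west | 2.50 | 26.5 | 72.2 |
| north-west | 5.00 | 38.7 | 61.3 |
| north-west | 10.0 | 46.6 | 51.8 |
| north-west | 20.0 | 57.5 | 42.4 |

(scatter of a reading: 1 percentage point)

- no earlier run changes the charge of precatalyst; that part of a forecast is a guess

* factor on the rate of making product when 20% of the starting material are converted if reagent is charged twice over
* factor on the rate when 20% of the starting material are converted if precatalyst is charged at 250 mM instead

Define the reagent draw, the share of its own charge that the reagent has lost, as product fraction times starting-material charge over reagent charge: in the north-west run at 1.33 h it is 17.8%. Set the runs side by side at that time: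

- west: charge ratio 0.250, product 61.2%, draw 15.3%
- north-east: charge ratio 0.375, product 44.2%, draw 16.6%
- north-west: charge ratio 1.00, product 17.8%, draw 17.8%

Read down the columns. The charge ratio changes by a factor 4.00, but the draw changes by a factor 1.16. The west and north-west runs differ in both charges, so this is no clean test; as a working assumption, take the rate as following the amount of reagent.

Now read along the north-west run. Between its first two readings the draw runs at 0.556 of its earlier pace, less than the 73.5% of the reagent reckoned to remain at the second reading. As a second working assumption, take the pace as falling with the clock as well.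

In the flask, 20% conversion needs a draw of 10.0%. With twice the reagent it needs 5.00%, which comes earlier on the clock, at a faster pace. My reckoning is therefore a factor above 2 on dbl. No run varies the precatalyst, so ratio stays a guess near proportion.

The forecast says 1.6 for dbl, with the reagent “probably near the saturating shoulder”, which differs from my reckoning, and 4 for ratio.

The simulation gives 2.46 for dbl and 4.71 for ratio.

    2 free catalyst → spent catalyst (k = 0.00739 M⁻¹ s⁻¹)
    precatalyst ⇌ free catalyst (K = 0.942, k = 0.00267 s⁻¹)
    starting material + reagent + free catalyst → product + free catalyst, rate k3*[starting material]*[reagent]*[free catalyst]/(1 + ([starting material]/sat3)) (0.101 M, k = 0.0263 M⁻² s⁻¹)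

When the flask reaches 20% conversion, at 0.650 h, free catalyst is 35.3% of the catalyst, and at 1.50 h it is 25.7%. The flask's draw at that later time is 19.1%, beside 17.8% for the north-west run at 1.33 h. Starting material is the limiting reagent in the flask, with 0% of it left at 150 h, when the reagent stands at 50.0%, a draw of 50.0%.

(Readings and results are calculated for an exercise.)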